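**Plan**

- Lactone numbering used throughout: O1, C2(=O), C3, C4(H)=, C5(H2), C6(H). The retrosynthesis opens the lactone bond O1–C2, then cuts C3=C4 and C5–C6 in one stroke, then takes the enal back through Morita–Baylis–Hillman logic to nerol.
- Enabling feature: ring atoms C4 and C5 of the 5,6-dihydro-2H-pyran-2-one are a hidden acetaldehyde (C5 its α-carbon, C4 its carbonyl carbon). They lie between the allylic carbinol carbon C6 and the α-carbon C3 of the lactone carbonyl, so an enal (C6), an acetaldehyde enolsilane (C5–C4) and an α-homoprenyl phosphonate (C3) can be joined in one flask.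
- Forward order: nerol → C7 Z-aldehyde 5 → Morita–Baylis–Hillman adduct → E-enal 11 carrying the acetate; phosphonate 14 in one step; three-component union to the open chain 17; the only ring is closed last by lactonization.
- Stereochemistry: C6 (S) from a catalyst-controlled Mukaiyama aldol on the Si face of 11; the 6Z side-chain alkene comes with nerol; the 2E side-chain alkene from a thermodynamic 1,3-acetate shift; the ring alkene from a Z-selective olefination, then locked by the ring.
- Helpers: the TBS group delivered to O1 by the enolsilane and the TBDPS group on the primary alcohol are removed in the last step; the phosphoryl group leaves in the key step itself.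

Key step: step 9

Assumption: compounds 1, 6, 12, 13 and 15 are bought; the aldol catalyst is the imidodiphosphorimidate acid HN[P(=NSO2CF3)(O2Ar*)]2 with O2Ar* = (S)-3,3'-bis[3,5-bis(trifluoromethyl)phenyl]-1,1'-binaphthalene-2,2'-diolate, and its mirror image is to be taken instead if a trial run shows the opposite facial sense.

**Route**

Step 1
Reactants: 1 nerol, (2Z)-3,7-dimethylocta-2,6-dien-1-ol
Product: 2 tert-butyl{[(2Z)-3,7-dimethylocta-2,6-dien-1-yl]oxy}diphenylsilane
Conditions: t-BuPh2SiCl, imidazole, DMF, 0 °C → rt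
Reagents that add atoms: tert-butyl(chloro)diphenylsilane, CC(C)(C)[Si](Cl)(c1ccccc1)c1ccccc1
Why: Imidazole-promoted silylation of the primary allylic alcohol should give a robust silyl ether that also deactivates the neighbouring alkene, inductively and sterically, for step 2; no stereocenter is formed.

Step 2
Reactants: 2 tert-butyl{[(2Z)-3,7-dimethylocta-2,6-dien-1-yl]oxy}diphenylsilane
Product: 3 tert-butyl{[(2Z)-5-(3,3-dimethyloxiran-2-yl)-3-methylpent-2-en-1-yl]oxy}diphenylsilane (racemic)
Conditions: mCPBA (1.0 equiv), NaHCO3, CH2Cl2, −20 → 0 °C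
Reagents that add atoms: 3-chloroperoxybenzoic acid, OOC(=O)c1cccc(Cl)c1
Why: Prilezhaev epoxidation should take the more electron-rich, unhindered terminal trisubstituted alkene in preference to the alkene next to the silyloxymethyl group; the epoxide center is racemic and is destroyed in step 3.

Step 3
Reactants: 3 tert-butyl{[(2Z)-5-(3,3-dimethyloxiran-2-yl)-3-methylpent-2-en-1-yl]oxy}diphenylsilane
Product: 5 (4Z)-6-[(tert-butyldiphenylsilyl)oxy]-4-methylhex-4-enal, via vicinal diol 4 (not isolated)
Conditions: H5IO6, THF/H2O, 0 °C → rt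
Reagents that add atoms: none
Why: Acid-mediated hydrolysis of the epoxide to diol 4 (water attacks the tertiary carbon, so the aldehyde oxygen is the former epoxide oxygen) followed in the same flask by periodate glycol cleavage (Malaprade reaction) should give the aldehyde and acetone while the Z alkene and the silyl ether stay untouched.

Step 4
Reactants: 5 (4Z)-6-[(tert-butyldiphenylsilyl)oxy]-4-methylhex-4-enal; 6 methyl acrylate
Product: 7 methyl (6Z)-8-[(tert-butyldiphenylsilyl)oxy]-3-hydroxy-6-methyl-2-methylideneoct-6-enoate (racemic)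
Conditions: DABCO (1 equiv), 6 (3 equiv), MeOH, rt, several days
Reagents that add atoms: none
Why: The Morita–Baylis–Hillman reaction of an unhindered aliphatic aldehyde with methyl acrylate should install the α-methylene β-hydroxy ester; the carbinol center is racemic and is erased in step 7.

Step 5
Reactants: 7 methyl (6Z)-8-[(tert-butyldiphenylsilyl)oxy]-3-hydroxy-6-methyl-2-methylideneoct-6-enoate
Product: 8 (6Z)-8-[(tert-butyldiphenylsilyl)oxy]-6-methyl-2-methylideneoct-6-ene-1,3-diol (racemic)
Conditions: i-Bu2AlH (3.5 equiv), CH2Cl2, −78 → 0 °C; aq. Rochelle salt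
Reagents that add atoms: none
Why: i-Bu2AlH should reduce the conjugated ester in the 1,2-sense to the primary allylic alcohol (ester reduction) without touching the silyl ether or the alkenes.

Step 6
Reactants: 8 (6Z)-8-[(tert-butyldiphenylsilyl)oxy]-6-methyl-2-methylideneoct-6-ene-1,3-diol
Product: 9 (6Z)-8-[(tert-butyldiphenylsilyl)oxy]-3-hydroxy-6-methyl-2-methylideneoct-6-enal (racemic)
Conditions: TEMPO (10 mol%), PhI(OAc)2 (1.1 equiv), CH2Cl2, rt
Reagents that add atoms: none
Why: Oxoammonium (TEMPO) oxidation with PhI(OAc)2 as terminal oxidant is selective for the primary over the secondary allylic alcohol and should stop at the aldehyde.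

Step 7
Reactants: 9 (6Z)-8-[(tert-butyldiphenylsilyl)oxy]-3-hydroxy-6-methyl-2-methylideneoct-6-enal
Product: 11 [(2E,6Z)-8-[(tert-butyldiphenylsilyl)oxy]-2-formyl-6-methylocta-2,6-dien-1-yl] acetate, via secondary acetate 10 (not isolated)
Conditions: Ac2O, Et3N, DMAP (cat.), CH2Cl2, 0 °C; then DABCO (0.3 equiv), THF, rt
Reagents that add atoms: acetic anhydride, CC(=O)OC(C)=O
Why: O-Acetylation gives the Morita–Baylis–Hillman-type acetate 10, which the amine should transpose by a reversible SN2'–SN2' sequence (allylic 1,3-acetate shift) to the conjugated trisubstituted enal, expected as the thermodynamically preferred E isomer with the formyl group trans to the chain; the racemic carbinol center disappears.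

Step 8
Reactants: 12 methyl 2-[bis(2,2,2-trifluoroethoxy)phosphoryl]acetate; 13 5-bromo-2-methylpent-2-ene
Product: 14 methyl 2-[bis(2,2,2-trifluoroethoxy)phosphoryl]-6-methylhept-5-enoate (racemic)
Conditions: NaH, DMF, 0 °C; then 13, NaI (cat.), 50 °C
Reagents that add atoms: none
Why: C-Alkylation of the sodium salt of the phosphonoacetate with the primary homoallylic bromide (in situ Finkelstein activation) should give the α-substituted olefination reagent; its new center is racemic and is lost in step 9.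

Step 9
Reactants: 11 [(2E,6Z)-8-[(tert-butyldiphenylsilyl)oxy]-2-formyl-6-methylocta-2,6-dien-1-yl] acetate; 15 tert-butyldimethyl(vinyloxy)silane; 14 methyl 2-[bis(2,2,2-trifluoroethoxy)phosphoryl]-6-methylhept-5-enoate
Product: 17 methyl (2Z,5S,6E,10Z)-6-(acetoxymethyl)-5-[(tert-butyldimethylsilyl)oxy]-12-[(tert-butyldiphenylsilyl)oxy]-10-methyl-2-(4-methylpent-3-en-1-yl)dodeca-2,6,10-trienoate, via silyloxy aldehyde 16 (not isolated)
Conditions: 15 (1.5 equiv), HN[P(=NSO2CF3)(O2Ar*)]2 (1 mol%), toluene, −78 °C; then K salt of 14 [14, KN(SiMe3)2, 18-crown-6, THF, −78 °C], −78 → −40 °C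
Reagents that add atoms: none
Why: The acid is silylated in the flask by 15 to a silylium-type Lewis acid held in a chiral imidodiphosphorimidate ion pair, which activates the formyl group of 11 so that the terminal carbon of 15 adds to it (C5–C6) with transfer of the silyl group to the aldolate oxygen, and the aldehyde 16 so released (C4) is trapped in the same flask by the potassium phosphonate of 14, whose oxaphosphetane collapses to the C3=C4 alkene. The closest known reaction types are the catalytic asymmetric Mukaiyama single aldolization of acetaldehyde enolsilanes with aldehydes followed by one-pot olefination, and the Still–Gennari variant of the Horner–Wadsworth–Emmons reaction with α-alkyl phosphonates. No ring is closed here; the chain is only set up for the 6-exo-trig lactonization of step 10. The one new stereocenter, C6 (S), is set by the catalyst, which must direct 15 to the Si face of the aldehyde of 11. The step needs 1,2-addition and a single aldolization, which the α-branched enal and the bulky β-silyloxy group of 16 inside the confined ion pair should secure, and it needs the Z alkene (ester cis to C5), which the bis(trifluoroethyl) phosphonate under dissociating potassium/18-crown-6 conditions at low temperature should give by fast, irreversible elimination from the kinetically formed adduct.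

Step 10
Reactants: 17 methyl (2Z,5S,6E,10Z)-6-(acetoxymethyl)-5-[(tert-butyldimethylsilyl)oxy]-12-[(tert-butyldiphenylsilyl)oxy]-10-methyl-2-(4-methylpent-3-en-1-yl)dodeca-2,6,10-trienoate
Product: 19 (6S)-6-[(2E,6Z)-1-acetoxy-8-hydroxy-6-methylocta-2,6-dien-2-yl]-3-(4-methylpent-3-en-1-yl)-5,6-dihydro-2H-pyran-2-one, via hydroxy ester 18 (not isolated)
Conditions: HF·pyridine, pyridine, THF, 0 °C → rt; then PPTS (cat.), toluene, 40 °C
Reagents that add atoms: none
Why: Fluoride-mediated cleavage of both silyl ethers frees the C6 hydroxyl, which should close the six-membered lactone onto the cis-disposed methyl ester under mild acid (6-exo-trig transesterification) while the primary allylic acetate and the C6 configuration stay untouched.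

**Compound list**

1 | nerol, (2Z)-3,7-dimethylocta-2,6-dien-1-ol | CC(C)=CCC/C(C)=C\CO | starting material
2 | tert-butyl{[(2Z)-3,7-dimethylocta-2,6-dien-1-yl]oxy}diphenylsilane | CC(C)=CCC/C(C)=C\CO[Si](c1ccccc1)(c1ccccc1)C(C)(C)C | intermediate
3 | tert-butyl{[(2Z)-5-(3,3-dimethyloxiran-2-yl)-3-methylpent-2-en-1-yl]oxy}diphenylsilane (racemic) | CC1(C)OC1CC/C(C)=C\CO[Si](c1ccccc1)(c1ccccc1)C(C)(C)C | intermediate
4 | (6Z)-8-[(tert-butyldiphenylsilyl)oxy]-2,6-dimethyloct-6-ene-2,3-diol (racemic, not isolated) | CC(C)(O)C(O)CC/C(C)=C\CO[Si](c1ccccc1)(c1ccccc1)C(C)(C)C | intermediate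
5 | (4Z)-6-[(tert-butyldiphenylsilyl)oxy]-4-methylhex-4-enal | O=CCC/C(C)=C\CO[Si](c1ccccc1)(c1ccccc1)C(C)(C)C | intermediate
6 | methyl acrylate | C=CC(=O)OC | starting material
7 | methyl (6Z)-8-[(tert-butyldiphenylsilyl)oxy]-3-hydroxy-6-methyl-2-methylideneoct-6-enoate (racemic) | COC(=O)C(=C)C(O)CC/C(C)=C\CO[Si](c1ccccc1)(c1ccccc1)C(C)(C)C | intermediate
8 | (6Z)-8-[(tert-butyldiphenylsilyl)oxy]-6-methyl-2-methylideneoct-6-ene-1,3-diol (racemic) | OCC(=C)C(O)CC/C(C)=C\CO[Si](c1ccccc1)(c1ccccc1)C(C)(C)C | intermediate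
9 | (6Z)-8-[(tert-butyldiphenylsilyl)oxy]-3-hydroxy-6-methyl-2-methylideneoct-6-enal (racemic) | O=CC(=C)C(O)CC/C(C)=C\CO[Si](c1ccccc1)(c1ccccc1)C(C)(C)C | intermediate
10 | (6Z)-8-[(tert-butyldiphenylsilyl)oxy]-6-methyl-2-methylidene-1-oxooct-6-en-3-yl acetate (racemic, not isolated) | CC(=O)OC(CC/C(C)=C\CO[Si](c1ccccc1)(c1ccccc1)C(C)(C)C)C(=C)C=O | intermediate
11 | [(2E,6Z)-8-[(tert-butyldiphenylsilyl)oxy]-2-formyl-6-methylocta-2,6-dien-1-yl] acetate | CC(=O)OC/C(C=O)=C\CC/C(C)=C\CO[Si](c1ccccc1)(c1ccccc1)C(C)(C)C | intermediate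
12 | methyl 2-[bis(2,2,2-trifluoroethoxy)phosphoryl]acetate | COC(=O)CP(=O)(OCC(F)(F)F)OCC(F)(F)F | starting material
13 | 5-bromo-2-methylpent-2-ene | CC(C)=CCCBr | starting material
14 | methyl 2-[bis(2,2,2-trifluoroethoxy)phosphoryl]-6-methylhept-5-enoate (racemic) | COC(=O)C(CCC=C(C)C)P(=O)(OCC(F)(F)F)OCC(F)(F)F | intermediate
15 | tert-butyldimethyl(vinyloxy)silane | C=CO[Si](C)(C)C(C)(C)C | starting material
16 | [(2E,6Z)-2-[(1S)-1-[(tert-butyldimethylsilyl)oxy]-3-oxopropyl]-8-[(tert-butyldiphenylsilyl)oxy]-6-methylocta-2,6-dien-1-yl] acetate (not isolated) | CC(=O)OC/C(=C\CC/C(C)=C\CO[Si](c1ccccc1)(c1ccccc1)C(C)(C)C)[C@@H](O[Si](C)(C)C(C)(C)C)CC=O | intermediate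
17 | methyl (2Z,5S,6E,10Z)-6-(acetoxymethyl)-5-[(tert-butyldimethylsilyl)oxy]-12-[(tert-butyldiphenylsilyl)oxy]-10-methyl-2-(4-methylpent-3-en-1-yl)dodeca-2,6,10-trienoate | CC(=O)OC/C(=C\CC/C(C)=C\CO[Si](c1ccccc1)(c1ccccc1)C(C)(C)C)[C@@H](O[Si](C)(C)C(C)(C)C)C/C=C(/CCC=C(C)C)C(=O)OC | intermediate
18 | methyl (2Z,5S,6E,10Z)-6-(acetoxymethyl)-5,12-dihydroxy-10-methyl-2-(4-methylpent-3-en-1-yl)dodeca-2,6,10-trienoate (not isolated) | CC(=O)OC/C(=C\CC/C(C)=C\CO)[C@@H](O)C/C=C(/CCC=C(C)C)C(=O)OC | intermediate
19 | (6S)-6-[(2E,6Z)-1-acetoxy-8-hydroxy-6-methylocta-2,6-dien-2-yl]-3-(4-methylpent-3-en-1-yl)-5,6-dihydro-2H-pyran-2-one | CC(=O)OC/C(=C\CC/C(C)=C\CO)[C@@H]1CC=C(CCC=C(C)C)C(=O)O1 | target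

**Totals and risks**

Total steps: 10. Longest linear sequence: 9 steps (steps 1–7, 9 and 10); step 8 is a one-step side branch.

Steps most likely to fail, in order:

1. Step 9. The confined acid may not accept the long, α-branched enal, so that addition becomes slow, facial control poor or conjugate addition competitive. The olefination may also give part of the E ester, which cannot lactonize. The fallback sets out from 11 and comes back at 19. Asymmetric allylboration of 11 with the reagent enantiomer that adds to the Si face, expected to be (−)-B-allyldiisopinocampheylborane (made in the flask from (−)-B-methoxydiisopinocampheylborane and allylmagnesium bromide; Et2O, −78 °C, ethanolamine work-up), should give [(2E,6Z)-8-[(tert-butyldiphenylsilyl)oxy]-2-[(1S)-1-hydroxybut-3-en-1-yl]-6-methylocta-2,6-dien-1-yl] acetate F1. Separately, 14 is olefinated with aqueous formaldehyde and K2CO3 to methyl 6-methyl-2-methylidenehept-5-enoate F2, which LiOH hydrolyses to 6-methyl-2-methylidenehept-5-enoic acid F3. Esterification of F1 with F3 (DCC, DMAP, CH2Cl2) gives (4S,5E,9Z)-5-(acetoxymethyl)-11-[(tert-butyldiphenylsilyl)oxy]-9-methylundeca-1,5,9-trien-4-yl 6-methyl-2-methylidenehept-5-enoate F4. Ring-closing metathesis with the second-generation Grubbs catalyst (toluene, 80 °C) then closes the ring, with the ring alkene cis by necessity, to (6S)-6-[(2E,6Z)-1-acetoxy-8-[(tert-butyldiphenylsilyl)oxy]-6-methylocta-2,6-dien-2-yl]-3-(4-methylpent-3-en-1-yl)-5,6-dihydro-2H-pyran-2-one F5. HF·pyridine removes the silyl group to give 19.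

2. Step 7 (together with the sensitive hydroxy enal made in step 6). The α-methylene β-hydroxy aldehyde may oligomerize, and the acetate shift may stop short or equilibrate to an E/Z mixture. The fallback sets out from 7 and comes back at 11; it fixes the alkene geometry at the ester stage. N-Bromosuccinimide/Me2S (CH2Cl2, 0 °C) should convert 7 by SN2' displacement into methyl (2Z,6Z)-2-(bromomethyl)-8-[(tert-butyldiphenylsilyl)oxy]-6-methylocta-2,6-dienoate F6. i-Bu2AlH (CH2Cl2, −78 °C) reduces the ester to (2Z,6Z)-2-(bromomethyl)-8-[(tert-butyldiphenylsilyl)oxy]-6-methylocta-2,6-dien-1-ol F7. MnO2 (CH2Cl2, rt) oxidizes it to (2Z,6Z)-2-(bromomethyl)-8-[(tert-butyldiphenylsilyl)oxy]-6-methylocta-2,6-dienal F8. KOAc (18-crown-6, MeCN, rt) displaces bromide to give 11.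

3. Step 8. The weakly nucleophilic bis(trifluoroethyl) phosphonoacetate anion may alkylate slowly, with double alkylation and elimination of the bromide as competing processes. The fallback sets out from 13 and comes back at 14. The more nucleophilic sodium salt of trimethyl phosphonoacetate (NaH, DMF) is alkylated with 13 to methyl 2-(dimethoxyphosphoryl)-6-methylhept-5-enoate F9. Me3SiBr (CH2Cl2) converts it into methyl 2-{bis[(trimethylsilyl)oxy]phosphoryl}-6-methylhept-5-enoate F10. Oxalyl chloride with catalytic DMF gives methyl 2-(dichlorophosphoryl)-6-methylhept-5-enoate F11, and CF3CH2OH/Et3N then gives 14.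

**Further compounds**

F1 | step 9 | [(2E,6Z)-8-[(tert-butyldiphenylsilyl)oxy]-2-[(1S)-1-hydroxybut-3-en-1-yl]-6-methylocta-2,6-dien-1-yl] acetate | CC(=O)OC/C(=C\CC/C(C)=C\CO[Si](c1ccccc1)(c1ccccc1)C(C)(C)C)[C@@H](O)CC=C
F2 | step 9 | methyl 6-methyl-2-methylidenehept-5-enoate | C=C(CCC=C(C)C)C(=O)OC
F3 | step 9 | 6-methyl-2-methylidenehept-5-enoic acid | C=C(CCC=C(C)C)C(=O)O
F4 | step 9 | (4S,5E,9Z)-5-(acetoxymethyl)-11-[(tert-butyldiphenylsilyl)oxy]-9-methylundeca-1,5,9-trien-4-yl 6-methyl-2-methylidenehept-5-enoate | CC(=O)OC/C(=C\CC/C(C)=C\CO[Si](c1ccccc1)(c1ccccc1)C(C)(C)C)[C@@H](OC(=O)C(=C)CCC=C(C)C)CC=C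
F5 | step 9 | (6S)-6-[(2E,6Z)-1-acetoxy-8-[(tert-butyldiphenylsilyl)oxy]-6-methylocta-2,6-dien-2-yl]-3-(4-methylpent-3-en-1-yl)-5,6-dihydro-2H-pyran-2-one | CC(=O)OC/C(=C\CC/C(C)=C\CO[Si](c1ccccc1)(c1ccccc1)C(C)(C)C)[C@@H]1CC=C(CCC=C(C)C)C(=O)O1
F6 | step 7 | methyl (2Z,6Z)-2-(bromomethyl)-8-[(tert-butyldiphenylsilyl)oxy]-6-methylocta-2,6-dienoate | COC(=O)/C(CBr)=C/CC/C(C)=C\CO[Si](c1ccccc1)(c1ccccc1)C(C)(C)C
F7 | step 7 | (2Z,6Z)-2-(bromomethyl)-8-[(tert-butyldiphenylsilyl)oxy]-6-methylocta-2,6-dien-1-ol | OC/C(CBr)=C/CC/C(C)=C\CO[Si](c1ccccc1)(c1ccccc1)C(C)(C)C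
F8 | step 7 | (2Z,6Z)-2-(bromomethyl)-8-[(tert-butyldiphenylsilyl)oxy]-6-methylocta-2,6-dienal | O=C/C(CBr)=C/CC/C(C)=C\CO[Si](c1ccccc1)(c1ccccc1)C(C)(C)C
F9 | step 8 | methyl 2-(dimethoxyphosphoryl)-6-methylhept-5-enoate | COC(=O)C(CCC=C(C)C)P(=O)(OC)OC
F10 | step 8 | methyl 2-{bis[(trimethylsilyl)oxy]phosphoryl}-6-methylhept-5-enoate | COC(=O)C(CCC=C(C)C)P(=O)(O[Si](C)(C)C)O[Si](C)(C)C
F11 | step 8 | methyl 2-(dichlorophosphoryl)-6-methylhept-5-enoate | COC(=O)C(CCC=C(C)C)P(=O)(Cl)Cl
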